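I had 3 questions about the amount of single ring at 5.0 d, and 4 flasks that differ in their charge of substrate.

| setting | grey | teal | maple | alder | ash | elm |
|---|---|---|---|---|---|---|
| substrate | 0.12 M | 0.51 M | 0.20 M | 0.15 M | 0.61 M | 0.40 M |
| remark | run made earlier | run made earlier |  |  |  |  |
| time |  |  | 5.0 d | 5.0 d | 5.0 d | 5.0 d |

| run | time / d | single ring / % | substrate / % |
|---|---|---|---|
| grey | 0.208 | 63.8 | 5.4 |
| grey | 0.625 | 71.3 | 0.7 |
| grey | 1.25 | 71.0 | 0 |
| grey | 1.67 | 72.0 | 0 |
| grey | 2.50 | 72.8 | 0 |
| teal | 0.208 | 36.5 | 1.4 |
| teal | 0.417 | 38.7 | 0 |
| teal | 0.625 | 38.9 | 0.5 |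
| teal | 1.25 | 40.4 | 0 |
| teal | 2.50 | 41.1 | 0.8 |

(standard deviation of a reading: 1 percentage point)

1. all flasks from highest to lowest amount of single ring, in percent of the substrate charged, at 5.0 d (maple / alder / ash / elm)
2. the amount of single ring, in percent of the substrate charged of the flask you put first, at 5.0 d
3. the amount of single ring, in percent of the substrate charged of the flask you put last, at 5.0 d

I took the last reading of each run, at 2.50 d, as its plateau, since grey's substrate reading had reached 0% by 1.25 d. What remained to reckon with was the charge.

1. Bound from above. I assumed the yield falls as the charge rises, as it did from 72.8% in grey to 41.1% in teal. On that assumption alder stays under 72.8% and ash under 41.1%, and the order runs alder, maple, elm, ash.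
2. Bound from below. The concentration of single ring, reckoned from these last readings, rose from 0.0874 M in grey to 0.210 M in teal, and I assumed it does not fall with charge. On that assumption alder holds at least 58.2% and ash at least 34.4%.
3. Tightening. I defined the even-split charge as the charge at which single ring and the rest take equal shares, that is, selectivity one. It is c·Y/(1−Y) for a yield Y at charge c. Grey gives 0.321 M and teal 0.356 M. With Y = 1/(1+c/split), alder lands between 68.2% and 70.3%, and ash between 34.5% and 36.8%.
4. The forecast. It gave alder > maple > elm > ash, with 69% and 37%, noting “Both forms agree closely when interpolating”. Its top stands inside my alder range, and its low just above the upper end of my ash range.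

The flasks gave alder > maple > elm > ash, with 65.8% and 36.7%. The forecast's order holds and both its values fall within the tolerance. Ash lies in my range, while alder lies below its range, though above its bound from below.

    substrate → single ring (k = 1.40 × 10⁻⁴ /s)
    2 substrate → open dimer (k = 6.20 × 10⁻⁴ /M/s)
    substrate + open dimer → open trimer (k = 1.20 × 10⁻⁴ /M/s)
    open dimer → ring dimer (k = 4.30 × 10⁻⁶ /s)
    substrate + single ring ⇌ idle adduct, settled at all times (K = 6.30 /M)
    substrate → decomposition product (k = 2.50 × 10⁻⁹ /s)

Read back from these results, the even-split charge is 0.289 M in alder and 0.353 M in ash, so it is smaller in alder than in ash. The neighbouring flask is ash charged with 1.5 M of substrate. The same reckoning gives 17.6% from grey and 19.2% from teal, with bounds of 14.0% and 41.1%. At 5.0 d that flask held 20.7% of single ring, an even-split charge of 0.392 M.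

The earlier runs and the new flask were generated by integration from invented constants, and the scatter is random.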